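## Analysis of the target

The target 23 is a flavone: a chromen-4-one in which benzene ring A (C4a, C5, C6, C7, C8, C8a) is fused to pyranone ring C (O1, C2, C3, C4), with aryl ring B on C2. It is a kaempferol 3-methyl ether whose ring B carries two 3-methylbut-2-enyl (prenyl) groups at C3' and C5', on either side of the 4'-hydroxyl. There is no stereocenter, and the prenyl double bonds carry geminal methyl groups, so no alkene geometry has to be set. The sensitive groups are the two prenyl groups ortho to a phenol and the three phenols of different acidity. The prenyl groups close to chromans or add HX under acid, and they are lost to hydrogenation and to electrophilic oxidants. The difficulty lies in telling four oxygens apart (one methyl ether at C3 beside free hydroxyls at C5, C7 and C4') and in placing two prenyl groups on carbon. The strategy rests on ring A. Its oxygens at C5 and C7 are meta to each other, C6 and C8 are unsubstituted, and it is fused at the C4a–C8a bond. This is the pattern that a vinylketene and a siloxyalkyne give, with the C5=C6 double bond of a monocyclic pyranone as the vinyl unit. Ring C, with its C3 oxygen, C4 carbonyl and C2 substituent, maps onto kojic acid 6.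

## Retrosynthetic reasoning

**23 from 22.** The two O–Si bonds at O7 and O4' are cut last. The silyl group on O7 is what remains of the oxygen substituent of the alkyne. The silyl group on O4' is needed because a free, unhindered phenol would add to the ketenes of the key step. Both leave under fluoride, which touches neither the methyl ether nor the prenyl groups, so the end game needs no acid.

**22 from 12 and 17.** Four bonds of ring A are cut: C8a–C8, C7–C8, C5–C6 and C4a–C5. Only the C4a–C8a bond stays, as the C5=C6 bond of the pyranone in diazoketone 12. Cutting here leaves ring C as a monocyclic pyranone on which every position is already fixed. The two oxygens of ring A come from different sources: O5 from the carbonyl of 12 and O7 from alkyne 17. They are therefore differentiated from the start. The forward reaction has to rearrange 12 to a ketene, add 17 in one orientation, and close and aromatise the ring without an oxidant.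

**12 from 10, and 10 from 9.** The bond between the acyl carbon and the diazo carbon is cut, which leads to carboxylic acid 10. Acid 10 is the oxidation product of the primary alcohol 9. Through the rearrangement, the hydroxymethyl carbon of 6 ends as C5 of the flavone and the added diazo carbon as C8. The forward steps must make an activated acyl derivative without free acid, because of the prenyl groups.

**9 from 8 and 5.** The C2–C1' bond between ring C and ring B is cut. C2 of bromopyranone 8 is a vinylogous acyl position and a good electrophile for cross-coupling. Ring B comes as arylboronate 5, whose boron sits between two hydrogens. This joins the two halves after each has been fully substituted.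

**8 from 7, and 7 from 6.** The O–CH3 bond and the C–Br bond are cut. In 7 the enolic hydroxyl is the only acidic one, so the methyl ether that must survive to the end is put on without any selectivity problem. In 6 the carbon ortho to that hydroxyl is the only nucleophilic ring position, so the bromine goes where ring B is needed.

**5 from 4, 4 from 3, and 3 from 1 and 2.** The C–B bond, the O–Si bond and the two aryl–CH2 bonds are cut. In 4-bromophenol 1 the bromine blocks the para position during C-prenylation with prenyl bromide 2 and afterwards becomes the handle for boron.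

**17 from 13 and 14.** The O–Si bond and the C–O bond are cut. Acetylene 13 is oxidised at one carbon to the ynolate and silylated on oxygen by triflate 14.

## Alternatives that were turned down

**Alternative 1:** The C4–C4a and O1–C8a bonds are cut. Ring A is then delivered as 3,5-bis(methoxymethoxy)benzyne A3 and the rest as (Z)-2-methoxy-3-aryl-acrylic acid A2. In the forward step the fluoride-released aryne inserts into the acyl C–O bond of A2. The carboxylate oxygen adds to the aryne carbon remote from the neighbouring alkoxy group, the aryl anion attacks the carbonyl, and the ortho-hydroxyaryl ketone A1 results.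
- For it: the step is convergent and brings the C3 methoxy group with it. The alkoxy group next to the triple bond steers the addition in the sense that is needed. On convergence at the key step this alternative is stronger than the chosen route, and it needs no light and no diazo compound.
- Against it: A3 is an unselective electrophile. The substrate offers it allylic C–H bonds of two prenyl groups for ene reactions and an electron-rich enol ether double bond for [2+2] addition. Simple O-arylation competes with acyl transfer.
- After the key step: A1 is still open in ring C. Closing it to the flavone needs a cyclisation and dehydrogenation with a halogen-based or similar oxidant in the presence of the prenyl groups. The three acetal protecting groups leave only under acid, the condition under which an ortho-prenylphenol closes to a chroman.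
- Comparison: the chosen route has ring C closed and at the right oxidation level from compound 8 on, and it ends with fluoride alone.

**Alternative 2:** The C3–C4 bond is cut and ring C is opened to dialdehyde A5. This is a salicylaldehyde ether whose ether carbon carries ring B and a formyl group. In the forward step a triazolium-derived carbene catalyst converts the aromatic aldehyde into an acyl anion equivalent, which adds to the aliphatic aldehyde. This closes the six-membered ring as the racemic trans-dihydroflavonol A4.
- For it: the conditions are mild and metal-free. The C3 hydroxyl of A4 is the only free hydroxyl, so its methylation is as unambiguous as the methylation of 7 in the chosen route; on that point the two are equal.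
- Against it: the catalyst must pick the hindered, electron-rich, doubly ortho-substituted aromatic aldehyde as the donor over the unhindered aliphatic one. The reverse polarity gives the isomeric 3-oxo compound. The aliphatic aldehyde of A5 carries an aryl and an aryloxy group on its alpha carbon, so it enolises and oxidises easily and is hard to prepare and keep.
- After the key step: the two stereocenters of A4 are made only to be removed by dehydrogenation to the flavonol, an oxidation that must spare two prenyl groups. Methylation and acidic removal of three acetals follow.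
- Comparison: three steps follow the key step, against one in the chosen route, and the stereochemical effort is wasted.

**Alternative 3:** The C4a–C5 bond is cut and ring A is opened to the linear methyl 9-aryl-3,5,7-trioxonon-8-enoate A7. In the forward step a magnesium alkoxide base chelates the polyketone, and the C6 carbanion attacks the ester carbon in a Claisen condensation. This gives ring A as the 2',4',6'-trihydroxychalcone A6.
- For it: ring A arises from acyclic material with no protecting group on its oxygens, from cheap reagents. On reagent simplicity and safety it is stronger than the chosen route.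
- Against it: A7 has to be made by acylating a polyanion with a cinnamoyl electrophile that also accepts conjugate addition. A7 can also cyclise by aldol reaction to a resorcylate, by lactonisation to a 4-hydroxy-2-pyranone, or by oxa-Michael addition to the enone.
- After the key step: A6 lacks the C3 oxygen. Ring C closure with C3 hydroxylation by an alkaline peroxide reaction of the Algar–Flynn–Oyamada type tends to give aurones when the chalcone carries a 6'-oxygen. The 3-hydroxyl would then have to be methylated beside a free, more acidic 7-hydroxyl, and the 4'-acetal removed with acid.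
- Comparison: the chosen route pays with a diazo compound and a photochemical step, but it never has to distinguish oxygens on the finished skeleton.

Key step: step 10

Assumption: (triisopropylsilyloxy)acetylene 17 is not treated as a stock chemical and is made in step 9; diazomethane is used as a freshly prepared, dried ethereal solution.

## Route

Step 1
Reactants: 1 4-bromophenol; 2 prenyl bromide (1-bromo-3-methylbut-2-ene)
Product: 3 4-bromo-2,6-bis(3-methylbut-2-enyl)phenol
Conditions: NaH (2.2 equiv), toluene, 0 °C to rt; 2 (2.2 equiv)
Reagents that add atoms: none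
Why: Ortho-C-alkylation of a sodium phenoxide: in toluene the phenoxide is a tight, aggregated ion pair with its oxygen covered by sodium, so the allylic bromide is attacked by the ortho carbons; bromine blocks the para position, and a second deprotonation and alkylation should give the 2,6-diprenylphenol.

Step 2
Reactants: 3 4-bromo-2,6-bis(3-methylbut-2-enyl)phenol
Product: 4 [4-bromo-2,6-bis(3-methylbut-2-enyl)phenoxy](tert-butyl)dimethylsilane
Conditions: TBSCl, imidazole, DMF, 40 °C
Reagents that add atoms: tert-butyldimethylsilyl chloride, CC(C)(C)[Si](C)(C)Cl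
Why: Silylation of a phenol with imidazole as base and acyl-transfer-type catalyst; the two ortho substituents slow the reaction but later shield the silyl ether from aqueous base, and the ether keeps the phenol from adding to ketenes in step 10.

Step 3
Reactants: 4 [4-bromo-2,6-bis(3-methylbut-2-enyl)phenoxy](tert-butyl)dimethylsilane
Product: 5 tert-butyldimethyl[4-(4,4,5,5-tetramethyl-1,3,2-dioxaborolan-2-yl)-2,6-bis(3-methylbut-2-enyl)phenoxy]silane
Conditions: B2pin2, Pd(dppf)Cl2 (3 mol %), KOAc, 1,4-dioxane, 85 °C
Reagents that add atoms: bis(pinacolato)diboron, CC1(C)OB(OC1(C)C)B1OC(C)(C)C(C)(C)O1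
Why: Miyaura borylation of an aryl bromide whose bromine lies between two hydrogens; trisubstituted alkenes are poor partners for the arylpalladium intermediate and the weak acetate base leaves the silyl ether alone.

Step 4
Reactants: 6 kojic acid (5-hydroxy-2-(hydroxymethyl)-4H-pyran-4-one)
Product: 7 2-bromo-3-hydroxy-6-(hydroxymethyl)-4H-pyran-4-one (6-bromokojic acid)
Conditions: NBS (1.0 equiv), DMF, 0 °C to rt
Reagents that add atoms: N-bromosuccinimide, O=C1CCC(=O)N1Br
Why: Electrophilic bromination of an enol: the carbon between the ring oxygen and the hydroxyl-bearing carbon is the beta carbon of the enol and the site at which kojic acid takes electrophiles, so one equivalent of the bromine source should give the monobromide.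

Step 5
Reactants: 7 2-bromo-3-hydroxy-6-(hydroxymethyl)-4H-pyran-4-one
Product: 8 2-bromo-6-(hydroxymethyl)-3-methoxy-4H-pyran-4-one
Conditions: MeI, K2CO3, acetone, rt
Reagents that add atoms: iodomethane, CI
Why: Williamson ether synthesis on the enolic hydroxyl, a vinylogous acid that carbonate deprotonates while the primary alcohol stays neutral; the methyl ether of the target is thereby set on the only candidate oxygen.

Step 6
Reactants: 8 2-bromo-6-(hydroxymethyl)-3-methoxy-4H-pyran-4-one; 5 tert-butyldimethyl[4-(4,4,5,5-tetramethyl-1,3,2-dioxaborolan-2-yl)-2,6-bis(3-methylbut-2-enyl)phenoxy]silane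
Product: 9 2-[4-(tert-butyldimethylsilyloxy)-3,5-bis(3-methylbut-2-enyl)phenyl]-6-(hydroxymethyl)-3-methoxy-4H-pyran-4-one
Conditions: Pd(dppf)Cl2 (5 mol %), K3PO4, 1,4-dioxane/H2O (10:1), 80 °C
Reagents that add atoms: none
Why: Suzuki–Miyaura coupling: the C–Br bond is that of a vinylogous acyl bromide and should undergo fast oxidative addition to zerovalent palladium, the boronate is unhindered, the free alcohol is tolerated, and the flanked aryl silyl ether should withstand the mild phosphate base.

Step 7
Reactants: 9 2-[4-(tert-butyldimethylsilyloxy)-3,5-bis(3-methylbut-2-enyl)phenyl]-6-(hydroxymethyl)-3-methoxy-4H-pyran-4-one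
Product: 10 6-[4-(tert-butyldimethylsilyloxy)-3,5-bis(3-methylbut-2-enyl)phenyl]-5-methoxy-4-oxo-4H-pyran-2-carboxylic acid
Conditions: TEMPO (20 mol %), PhI(OAc)2 (2.2 equiv), MeCN/H2O (1:1), rt
Reagents that add atoms: water, O
Why: Oxoammonium-catalysed oxidation of a primary alcohol to the aldehyde and, through its hydrate, to the acid; the activated pyranylmethanol reacts much faster than the trisubstituted alkenes, and the medium is only weakly acidic.

Step 8
Reactants: 10 6-[4-(tert-butyldimethylsilyloxy)-3,5-bis(3-methylbut-2-enyl)phenyl]-5-methoxy-4-oxo-4H-pyran-2-carboxylic acid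
Product: 12 2-[4-(tert-butyldimethylsilyloxy)-3,5-bis(3-methylbut-2-enyl)phenyl]-6-(2-diazoacetyl)-3-methoxy-4H-pyran-4-one, via acid chloride 11 (not isolated)
Conditions: 1-chloro-N,N,2-trimethylprop-1-en-1-amine, CH2Cl2, 0 °C to rt; then CH2N2 (excess), Et2O, -10 to 0 °C; AcOH quench
Reagents that add atoms: diazomethane, C=[N+]=[N-]; 1-chloro-N,N,2-trimethylprop-1-en-1-amine, CC(C)=C(Cl)N(C)C (chlorine of 11 only)
Why: Acylation of diazomethane by an acid chloride, the first half of the Arndt–Eistert sequence; the chloroenamine makes the chloride without releasing HCl, which would add to the prenyl double bonds, and the excess diazomethane takes up the HCl set free in the acylation.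

Step 9
Reactants: 13 acetylene; 14 triisopropylsilyl triflate
Product: 17 (triisopropylsilyloxy)acetylene, via lithium acetylide 15 (not isolated), via lithium ethynolate 16 (not isolated)
Conditions: 13 (excess), n-BuLi, THF, -78 °C; t-BuOOLi (from t-BuOOH and LiN(SiMe3)2, THF, -78 °C), -78 to -10 °C; 14, -78 to 0 °C
Reagents that add atoms: tert-butyl hydroperoxide, CC(C)(C)OO
Why: Oxidation of a lithium acetylide by lithium tert-butyl peroxide (attack of the acetylide carbon on the peroxide oxygen) gives the ynolate, which the bulky silyl triflate takes on oxygen and not on carbon; this is the usual route from 1-alkynes to 1-siloxy-1-alkynes, applied here to acetylene itself, with excess acetylene to hold back disproportionation of 15.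

Step 10
Reactants: 12 2-[4-(tert-butyldimethylsilyloxy)-3,5-bis(3-methylbut-2-enyl)phenyl]-6-(2-diazoacetyl)-3-methoxy-4H-pyran-4-one; 17 (triisopropylsilyloxy)acetylene
Product: 22 2-[4-(tert-butyldimethylsilyloxy)-3,5-bis(3-methylbut-2-enyl)phenyl]-5-hydroxy-3-methoxy-7-(triisopropylsilyloxy)-4H-chromen-4-one, via ketene 18 (not isolated), via cyclobutenone 19 (not isolated), via dienylketene 20 (not isolated), via cyclohexadienone 21 (not isolated)
Conditions: 17 (3 equiv), hν (450 nm LED), ClCH2CH2Cl, rt; then 80 °C
Reagents that add atoms: none
Why: Visible light excites the weak long-wavelength band of the diazoketone and not the aryl pyranone; nitrogen leaves while the pyranonyl group shifts from the carbonyl carbon to the diazo carbon (Wolff rearrangement), which forms C8a–C8 and gives ketene 18. The electron-rich alkyne 17 adds across the ketene C=C in a [2+2] cycloaddition, its unsubstituted carbon bonding to the ketene carbonyl carbon (C5–C6) and its oxygen-bearing carbon to the ketene CH (C7–C8), so the silyloxy group lands on C7 in cyclobutenone 19. Heating opens 19 by 4-electron electrocyclic cleavage to dienylketene 20, whose ketene carbon bonds to C5 of the pyranone (the future C4a) in a 6-electron electrocyclisation that closes ring A as a six-membered carbocycle; no other position is open, because the second neighbour of the ketene-bearing carbon is the ring oxygen. Tautomerisation of 21 gives the C5 phenol, held by a hydrogen bond to the C4 carbonyl, so no oxidant is needed and the new phenol is a poor trap for ketene. The closest known reaction type is the Danheiser benzannulation of aryl, heteroaryl and alkenyl alpha-diazo ketones with siloxyalkynes. No stereocenter remains in 22; the sp3 centres of 19 and 21 are transient. The ketene must choose the alkyne over the prenyl double bonds, which the much higher nucleophilicity of the ynol ether and its excess should secure, and the 4'-oxygen must stay silylated so that it cannot add to 18 or 20.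

Step 11
Reactants: 22 2-[4-(tert-butyldimethylsilyloxy)-3,5-bis(3-methylbut-2-enyl)phenyl]-5-hydroxy-3-methoxy-7-(triisopropylsilyloxy)-4H-chromen-4-one
Product: 23 5,7-dihydroxy-2-[4-hydroxy-3,5-bis(3-methylbut-2-enyl)phenyl]-3-methoxy-4H-chromen-4-one
Conditions: Bu4NF (2.5 equiv), AcOH (2.5 equiv), THF, 0 °C to rt
Reagents that add atoms: none
Why: Fluoride-induced cleavage of two aryl silyl ethers, driven by the Si–F bond and the phenoxide leaving groups; acetic acid keeps the medium near neutral, so the prenyl groups and the methyl ether should be untouched.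

## Compound list

1 | 4-bromophenol | Oc1ccc(Br)cc1 | starting material
2 | prenyl bromide (1-bromo-3-methylbut-2-ene) | CC(C)=CCBr | starting material
3 | 4-bromo-2,6-bis(3-methylbut-2-enyl)phenol | CC(C)=CCc1cc(Br)cc(CC=C(C)C)c1O | intermediate
4 | [4-bromo-2,6-bis(3-methylbut-2-enyl)phenoxy](tert-butyl)dimethylsilane | CC(C)=CCc1cc(Br)cc(CC=C(C)C)c1O[Si](C)(C)C(C)(C)C | intermediate
5 | tert-butyldimethyl[4-(4,4,5,5-tetramethyl-1,3,2-dioxaborolan-2-yl)-2,6-bis(3-methylbut-2-enyl)phenoxy]silane | CC(C)=CCc1cc(B2OC(C)(C)C(C)(C)O2)cc(CC=C(C)C)c1O[Si](C)(C)C(C)(C)C | intermediate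
6 | kojic acid | OCc1cc(=O)c(O)co1 | starting material
7 | 2-bromo-3-hydroxy-6-(hydroxymethyl)-4H-pyran-4-one | OCc1cc(=O)c(O)c(Br)o1 | intermediate
8 | 2-bromo-6-(hydroxymethyl)-3-methoxy-4H-pyran-4-one | COc1c(Br)oc(CO)cc1=O | intermediate
9 | 2-[4-(tert-butyldimethylsilyloxy)-3,5-bis(3-methylbut-2-enyl)phenyl]-6-(hydroxymethyl)-3-methoxy-4H-pyran-4-one | COc1c(-c2cc(CC=C(C)C)c(O[Si](C)(C)C(C)(C)C)c(CC=C(C)C)c2)oc(CO)cc1=O | intermediate
10 | 6-[4-(tert-butyldimethylsilyloxy)-3,5-bis(3-methylbut-2-enyl)phenyl]-5-methoxy-4-oxo-4H-pyran-2-carboxylic acid | COc1c(-c2cc(CC=C(C)C)c(O[Si](C)(C)C(C)(C)C)c(CC=C(C)C)c2)oc(C(=O)O)cc1=O | intermediate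
11 | 6-[4-(tert-butyldimethylsilyloxy)-3,5-bis(3-methylbut-2-enyl)phenyl]-5-methoxy-4-oxo-4H-pyran-2-carbonyl chloride | COc1c(-c2cc(CC=C(C)C)c(O[Si](C)(C)C(C)(C)C)c(CC=C(C)C)c2)oc(C(=O)Cl)cc1=O | intermediate
12 | 2-[4-(tert-butyldimethylsilyloxy)-3,5-bis(3-methylbut-2-enyl)phenyl]-6-(2-diazoacetyl)-3-methoxy-4H-pyran-4-one | COc1c(-c2cc(CC=C(C)C)c(O[Si](C)(C)C(C)(C)C)c(CC=C(C)C)c2)oc(C(=O)C=[N+]=[N-])cc1=O | intermediate
13 | acetylene | C#C | starting material
14 | triisopropylsilyl triflate | CC(C)[Si](OS(=O)(=O)C(F)(F)F)(C(C)C)C(C)C | starting material
15 | lithium acetylide | [Li+].[C-]#C | intermediate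
16 | lithium ethynolate | [Li+].[O-]C#C | intermediate
17 | (triisopropylsilyloxy)acetylene | C#CO[Si](C(C)C)(C(C)C)C(C)C | intermediate
18 | 2-{6-[4-(tert-butyldimethylsilyloxy)-3,5-bis(3-methylbut-2-enyl)phenyl]-5-methoxy-4-oxo-4H-pyran-2-yl}ethenone (pyranonylketene) | COc1c(-c2cc(CC=C(C)C)c(O[Si](C)(C)C(C)(C)C)c(CC=C(C)C)c2)oc(C=C=O)cc1=O | intermediate
19 | 4-{6-[4-(tert-butyldimethylsilyloxy)-3,5-bis(3-methylbut-2-enyl)phenyl]-5-methoxy-4-oxo-4H-pyran-2-yl}-3-(triisopropylsilyloxy)cyclobut-2-en-1-one (racemic) | COc1c(-c2cc(CC=C(C)C)c(O[Si](C)(C)C(C)(C)C)c(CC=C(C)C)c2)oc(C2C(=O)C=C2O[Si](C(C)C)(C(C)C)C(C)C)cc1=O | intermediate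
20 | 4-{6-[4-(tert-butyldimethylsilyloxy)-3,5-bis(3-methylbut-2-enyl)phenyl]-5-methoxy-4-oxo-4H-pyran-2-yl}-3-(triisopropylsilyloxy)buta-1,3-dien-1-one (ketenyl carbon and pyranonyl group cis on the central double bond) | O=C=C/C(O[Si](C(C)C)(C(C)C)C(C)C)=C\c1cc(=O)c(OC)c(-c2cc(CC=C(C)C)c(O[Si](C)(C)C(C)(C)C)c(CC=C(C)C)c2)o1 | intermediate
21 | 2-[4-(tert-butyldimethylsilyloxy)-3,5-bis(3-methylbut-2-enyl)phenyl]-3-methoxy-7-(triisopropylsilyloxy)-4aH-chromene-4,5-dione (racemic keto tautomer) | COC1=C(c2cc(CC=C(C)C)c(O[Si](C)(C)C(C)(C)C)c(CC=C(C)C)c2)OC2=CC(O[Si](C(C)C)(C(C)C)C(C)C)=CC(=O)C2C1=O | intermediate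
22 | 2-[4-(tert-butyldimethylsilyloxy)-3,5-bis(3-methylbut-2-enyl)phenyl]-5-hydroxy-3-methoxy-7-(triisopropylsilyloxy)-4H-chromen-4-one | COc1c(-c2cc(CC=C(C)C)c(O[Si](C)(C)C(C)(C)C)c(CC=C(C)C)c2)oc2cc(O[Si](C(C)C)(C(C)C)C(C)C)cc(O)c2c1=O | intermediate
23 | 5,7-dihydroxy-2-[4-hydroxy-3,5-bis(3-methylbut-2-enyl)phenyl]-3-methoxy-4H-chromen-4-one | COc1c(-c2cc(CC=C(C)C)c(O)c(CC=C(C)C)c2)oc2cc(O)cc(O)c2c1=O | target

## Step count and least certain steps

Total step count: 11. Longest linear sequence: 8 steps (steps 1, 2, 3, 6, 7, 8, 10, 11).

**Step 10 (key step).** The most likely failure is loss of the ketene before it meets the alkyne. The 2-aryl-pyranone chromophore may take up part of the light, which makes the rearrangement slow, and a slowly formed ketene 18 can dimerise or be hydrolysed by traces of water. The 6-electron closure may also need more heat than the ring opening, because it interrupts the conjugation of the pyranone. The fallback sets out from diazoketone 12 and comes back at cyclobutenone 19; it makes the same ketene without light.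
- 12 is rearranged in the dark with silver benzoate (PhCO2Ag) and Et3N in aqueous THF, where water takes up the ketene to give {6-[4-(tert-butyldimethylsilyloxy)-3,5-bis(3-methylbut-2-enyl)phenyl]-5-methoxy-4-oxo-4H-pyran-2-yl}acetic acid F1.
- The chloroenamine of step 8 converts it into the corresponding acetyl chloride F2.
- Slow addition of F2 to Et3N and 17 in toluene generates 18 by dehydrochlorination at a rate the alkyne can match. The [2+2] cycloaddition gives 19, which is heated as in step 10 to reach 22.

**Step 9.** Lithium acetylide 15 may disproportionate to the insoluble dilithium salt on warming, before it is oxidised. Silylation may also take place partly on carbon, and the ynol ether may hydrolyse during isolation. The fallback sets out from triflate 14 and comes back at 17.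
- Chloroacetaldehyde is converted with 14 and iPr2NEt in CH2Cl2 into the silyl enol ether (2-chlorovinyloxy)triisopropylsilane F3 (E/Z mixture).
- Two equivalents of LiN(iPr)2 in THF at -78 °C remove HCl and give the lithium alkynyl ether, which is protonated on work-up to 17. This is the dehydrohalogenation by which alkoxyacetylenes are classically made.

**Step 8.** Diazomethane may add as a 1,3-dipole to the electron-poor double bond of the acylpyranone, in competition with acylation, and too little diazomethane would let HCl convert the product into the chloromethyl ketone. The fallback sets out from acid chloride 11 and comes back at 12, without diazomethane.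
- Me2CuLi in THF at -78 °C converts 11 into the methyl ketone 6-acetyl-2-[4-(tert-butyldimethylsilyloxy)-3,5-bis(3-methylbut-2-enyl)phenyl]-3-methoxy-4H-pyran-4-one F4.
- Its lithium enolate (LiN(SiMe3)2, -78 °C) is acylated with 2,2,2-trifluoroethyl trifluoroacetate to the trifluoromethyl 1,3-diketone F5.
- Methanesulfonyl azide with Et3N and water in MeCN transfers the diazo group with loss of the trifluoroacetyl group (detrifluoroacetylative diazo transfer) to give 12.

**Step 1.** O-alkylation may compete with C-alkylation, the reaction may stop at the mono-prenyl stage, and the ortho-prenylphenol may cyclise to a chroman; all of these lower the selectivity. The fallback sets out from 1 and comes back at 4.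
- O-allylation (allyl bromide, K2CO3, acetone) gives 1-(allyloxy)-4-bromobenzene F6.
- Aromatic Claisen rearrangement (N,N-diethylaniline, 190 °C) gives 2-allyl-4-bromophenol F7.
- The same two operations repeated give 2-allyl-1-(allyloxy)-4-bromobenzene F8 and 2,6-diallyl-4-bromophenol F9.
- Silylation as in step 2 gives (2,6-diallyl-4-bromophenoxy)(tert-butyl)dimethylsilane F10.
- Cross-metathesis with excess 2-methyl-2-butene and second-generation Grubbs catalyst in CH2Cl2 turns both allyl groups into prenyl groups and gives 4.

## Further compounds

F1 | step 10 | {6-[4-(tert-butyldimethylsilyloxy)-3,5-bis(3-methylbut-2-enyl)phenyl]-5-methoxy-4-oxo-4H-pyran-2-yl}acetic acid | COc1c(-c2cc(CC=C(C)C)c(O[Si](C)(C)C(C)(C)C)c(CC=C(C)C)c2)oc(CC(=O)O)cc1=O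
F2 | step 10 | {6-[4-(tert-butyldimethylsilyloxy)-3,5-bis(3-methylbut-2-enyl)phenyl]-5-methoxy-4-oxo-4H-pyran-2-yl}acetyl chloride | COc1c(-c2cc(CC=C(C)C)c(O[Si](C)(C)C(C)(C)C)c(CC=C(C)C)c2)oc(CC(=O)Cl)cc1=O
F3 | step 9 | (2-chlorovinyloxy)triisopropylsilane (E/Z mixture) | ClC=CO[Si](C(C)C)(C(C)C)C(C)C
F4 | step 8 | 6-acetyl-2-[4-(tert-butyldimethylsilyloxy)-3,5-bis(3-methylbut-2-enyl)phenyl]-3-methoxy-4H-pyran-4-one | COc1c(-c2cc(CC=C(C)C)c(O[Si](C)(C)C(C)(C)C)c(CC=C(C)C)c2)oc(C(C)=O)cc1=O
F5 | step 8 | 1-{6-[4-(tert-butyldimethylsilyloxy)-3,5-bis(3-methylbut-2-enyl)phenyl]-5-methoxy-4-oxo-4H-pyran-2-yl}-4,4,4-trifluorobutane-1,3-dione | COc1c(-c2cc(CC=C(C)C)c(O[Si](C)(C)C(C)(C)C)c(CC=C(C)C)c2)oc(C(=O)CC(=O)C(F)(F)F)cc1=O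
F6 | step 1 | 1-(allyloxy)-4-bromobenzene | C=CCOc1ccc(Br)cc1
F7 | step 1 | 2-allyl-4-bromophenol | C=CCc1cc(Br)ccc1O
F8 | step 1 | 2-allyl-1-(allyloxy)-4-bromobenzene | C=CCOc1ccc(Br)cc1CC=C
F9 | step 1 | 2,6-diallyl-4-bromophenol | C=CCc1cc(Br)cc(CC=C)c1O
F10 | step 1 | (2,6-diallyl-4-bromophenoxy)(tert-butyl)dimethylsilane | C=CCc1cc(Br)cc(CC=C)c1O[Si](C)(C)C(C)(C)C
A1 | alternative 1 | 2'-hydroxy-alpha-methoxy-4',6',4-tris(methoxymethoxy)-3,5-bis(3-methylbut-2-enyl)chalcone | O=C(c1c(O)cc(OCOC)cc1OCOC)/C(OC)=C/c1cc(CC=C(C)C)c(OCOC)c(CC=C(C)C)c1
A2 | alternative 1 | (Z)-2-methoxy-3-[4-(methoxymethoxy)-3,5-bis(3-methylbut-2-enyl)phenyl]acrylic acid | OC(=O)/C(OC)=C/c1cc(CC=C(C)C)c(OCOC)c(CC=C(C)C)c1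
A3 | alternative 1 | 3,5-bis(methoxymethoxy)benzyne | COCOC1=CC(OCOC)=CC#C1
A4 | alternative 2 | trans-5,7,4'-tris(methoxymethoxy)-3',5'-bis(3-methylbut-2-enyl)dihydroflavonol (racemic, one enantiomer drawn) | O=C1c2c(OCOC)cc(OCOC)cc2O[C@H](c2cc(CC=C(C)C)c(OCOC)c(CC=C(C)C)c2)[C@H]1O
A5 | alternative 2 | 2-{1-[4-(methoxymethoxy)-3,5-bis(3-methylbut-2-enyl)phenyl]-2-oxoethoxy}-4,6-bis(methoxymethoxy)benzaldehyde (racemic) | O=Cc1c(OCOC)cc(OCOC)cc1OC(C=O)c1cc(CC=C(C)C)c(OCOC)c(CC=C(C)C)c1
A6 | alternative 3 | 2',4',6'-trihydroxy-4-(methoxymethoxy)-3,5-bis(3-methylbut-2-enyl)chalcone | O=C(/C=C/c1cc(CC=C(C)C)c(OCOC)c(CC=C(C)C)c1)c1c(O)cc(O)cc1O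
A7 | alternative 3 | methyl (E)-9-[4-(methoxymethoxy)-3,5-bis(3-methylbut-2-enyl)phenyl]-3,5,7-trioxonon-8-enoate | COC(=O)CC(=O)CC(=O)CC(=O)/C=C/c1cc(CC=C(C)C)c(OCOC)c(CC=C(C)C)c1
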